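**Retrosynthetic overview**
- The strategy rests on the ether oxygen O1, which links the C2 stereocentre to ring A carbon C8a. Ring C is therefore closed last by forming O1–C8a from an (S)-C2 carbinol and a C8a bromide (palladium aryl etherification), so the C2–O bond is never broken and the configuration is retained.
- The target follows from the cyclised flavan by C4 desilylation, oxidation to the C4 ketone and MOM cleavage.
- The open-chain carbinol comes from CBS reduction of an aryl ketone. That ketone is the silylated aldol adduct (C3–C4 bond) of 4-(methoxymethoxy)acetophenone and the ring A 2-bromobenzaldehyde.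
- The ring A aldehyde comes from 5-bromoresorcinol by formylation, iodination between the two oxygens, MOM protection and iodide-selective Suzuki coupling (C6–C1'' bond). The (E)-alkenylboronate partner comes from (S)-citronellal by aldehyde-to-alkyne dehydration and hydroboration.
- Rings A and B are bought; ring C is the only ring formed.

Key step: step 11

Assumption: the aldol step is not stereocontrolled, so the aldol adduct and every compound up to the flavan-4-ol are carried as mixtures of the two C4 epimers (flavanone numbering); this centre is erased by the oxidation to the ketone.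

**Route**

Step 1
Reactants: 1 (S)-citronellal
Product: 3 (S)-3,7-dimethyloct-6-en-1-yne, via alkenyl nonaflate 2 (not isolated)
Conditions: n-C4F9SO2F (NfF), phosphazene base t-BuN=P(pyrrolidino)3 (BTPP, 2.3 equiv), DMF, −20 °C → rt
Reagents that add atoms: none
Why: One-pot aldehyde-to-alkyne dehydration (O-nonaflation of the enolate, then E2 loss of nonaflate); the medium is non-acidic, so the ene/Prins cyclisation typical of citronellal is avoided, and the C3 stereocentre is not part of the enolate.

Step 2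
Reactants: 3 (S)-3,7-dimethyloct-6-en-1-yne
Product: 4 2-[(1E,3S)-3,7-dimethylocta-1,6-dien-1-yl]-4,4,5,5-tetramethyl-1,3,2-dioxaborolane
Conditions: HBpin, Cp2ZrHCl (10 mol%), Et3N (10 mol%), neat, 60 °C
Reagents that add atoms: pinacolborane, [H]B1OC(C)(C)C(C)(C)O1
Why: Cp2ZrHCl-catalysed hydroboration of a terminal alkyne; syn, anti-Markovnikov addition should give the (E)-alkenylboronate while the trisubstituted alkene stays inert.

Step 3
Reactants: 5 5-bromoresorcinol
Product: 7 2-bromo-4,6-dihydroxybenzaldehyde, via aryl iminium chloride 6 (not isolated)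
Conditions: POCl3, DMF, MeCN, 0 °C → rt; then H2O, 50 °C
Reagents that add atoms: N,N-dimethylformamide, CN(C)C=O; water, O
Why: Vilsmeier–Haack formylation; the chloroiminium ion should attack para to one hydroxyl and ortho to the other (as with orcinol), and the iminium salt is hydrolysed to the aldehyde.

Step 4
Reactants: 7 2-bromo-4,6-dihydroxybenzaldehyde
Product: 8 6-bromo-2,4-dihydroxy-3-iodobenzaldehyde
Conditions: I2 (1.0 equiv), NaHCO3, THF/H2O, 0 °C
Reagents that add atoms: iodine, II
Why: Electrophilic aromatic iodination of the phenolate; the carbon between the two oxygens is ortho to both donors and is less hindered and less inductively deactivated than the carbon next to bromine.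

Step 5
Reactants: 8 6-bromo-2,4-dihydroxy-3-iodobenzaldehyde
Product: 9 6-bromo-3-iodo-2,4-bis(methoxymethoxy)benzaldehyde
Conditions: MOMCl (excess), i-Pr2NEt, CH2Cl2, 0 °C → rt
Reagents that add atoms: chloromethyl methyl ether, COCCl
Why: O-Alkylation of both phenols (MOM acetal formation); the hydrogen-bonded hydroxyl next to the aldehyde reacts last and is driven by excess reagent.

Step 6
Reactants: 9 6-bromo-3-iodo-2,4-bis(methoxymethoxy)benzaldehyde; 4 2-[(1E,3S)-3,7-dimethylocta-1,6-dien-1-yl]-4,4,5,5-tetramethyl-1,3,2-dioxaborolane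
Product: 10 6-bromo-3-[(1E,3S)-3,7-dimethylocta-1,6-dien-1-yl]-2,4-bis(methoxymethoxy)benzaldehyde
Conditions: Pd(PPh3)4 (5 mol%), K3PO4, 1,4-dioxane/H2O, 60 °C
Reagents that add atoms: none
Why: Suzuki–Miyaura coupling; zerovalent palladium should add to the C–I bond far faster than to the C–Br bond, and transmetalation and reductive elimination keep the E geometry.

Step 7
Reactants: 11 1-(4-hydroxyphenyl)ethanone
Product: 12 1-[4-(methoxymethoxy)phenyl]ethanone
Conditions: MOMCl, i-Pr2NEt, CH2Cl2, 0 °C → rt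
Reagents that add atoms: chloromethyl methyl ether, COCCl
Why: Phenol O-alkylation (MOM protection), which masks the acidic phenol before enolate formation.

Step 8
Reactants: 12 1-[4-(methoxymethoxy)phenyl]ethanone; 10 6-bromo-3-[(1E,3S)-3,7-dimethylocta-1,6-dien-1-yl]-2,4-bis(methoxymethoxy)benzaldehyde
Product: 15 3-{6-bromo-3-[(1E,3S)-3,7-dimethylocta-1,6-dien-1-yl]-2,4-bis(methoxymethoxy)phenyl}-3-hydroxy-1-[4-(methoxymethoxy)phenyl]propan-1-one (both C3 epimers), via lithium enolate 13 (not isolated), via lithium aldolate 14 (not isolated)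
Conditions: LiN(i-Pr)2, THF, −78 °C; then 10, −78 °C; aq. NH4Cl at −78 °C
Reagents that add atoms: none
Why: Directed aldol addition of a preformed lithium enolate to a non-enolisable aldehyde, quenched cold to avoid retro-aldol cleavage and dehydration to the chalcone; the new carbinol centre forms without control and is destroyed later.

Step 9
Reactants: 15 aldol adduct (both C3 epimers)
Product: 16 3-{6-bromo-3-[(1E,3S)-3,7-dimethylocta-1,6-dien-1-yl]-2,4-bis(methoxymethoxy)phenyl}-3-[(tert-butyldimethylsilyl)oxy]-1-[4-(methoxymethoxy)phenyl]propan-1-one (both C3 epimers)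
Conditions: TBSOTf, 2,6-lutidine, CH2Cl2, −78 °C
Reagents that add atoms: tert-butyldimethylsilyl trifluoromethanesulfonate, CC(C)(C)[Si](C)(C)OS(=O)(=O)C(F)(F)F
Why: Silylation of the hindered secondary benzylic alcohol with a silyl triflate and a hindered pyridine base; at low temperature the aryl MOM ethers and the ketone should be left alone.

Step 10
Reactants: 16 silyl ether ketone (both C3 epimers)
Product: 17 (1S)-3-{6-bromo-3-[(1E,3S)-3,7-dimethylocta-1,6-dien-1-yl]-2,4-bis(methoxymethoxy)phenyl}-3-[(tert-butyldimethylsilyl)oxy]-1-[4-(methoxymethoxy)phenyl]propan-1-ol (both C3 epimers)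
Conditions: (R)-2-methyl-CBS-oxazaborolidine (20 mol%), catecholborane, toluene, −78 → −40 °C; aq. NH4Cl work-up
Reagents that add atoms: none
Why: CBS (Corey–Bakshi–Shibata) reduction; the (R)-oxazaborolidine binds the ketone with the aryl group as the large substituent and directs hydride to the Re face, which should set the (S)-carbinol under catalyst control in both C3 epimers, and catecholborane does not hydroborate the alkenes at this temperature.

Step 11
Reactants: 17 (1S)-bromo carbinol (both C3 epimers)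
Product: 18 (2S)-4-[(tert-butyldimethylsilyl)oxy]-6-[(1E,3S)-3,7-dimethylocta-1,6-dien-1-yl]-5,7-bis(methoxymethoxy)-2-[4-(methoxymethoxy)phenyl]chromane (both C4 epimers)
Conditions: Pd2(dba)3 (2.5 mol%), t-BuXPhos (6 mol%), Cs2CO3 (1.5 equiv), toluene, 80 °C
Reagents that add atoms: none
Why: Zerovalent palladium carrying t-BuXPhos inserts into the C8a–Br bond, Cs2CO3 turns the C2 hydroxyl into a palladium-bound alkoxide to give a seven-membered aryl(alkoxo)palladium chelate (Pd, C8a, C4a, C4, C3, C2, O), and C–O reductive elimination forms O1–C8a. The closest known reaction type is the palladium-catalysed intramolecular etherification of aryl bromides with secondary alcohols (Buchwald–Hartwig C–O coupling) that gives 2-substituted chromans. Ring C is closed as a six-membered ring (O1, C2, C3, C4, C4a, C8a) by this intramolecular C(sp2)–O reductive elimination at the aryl carbon. No stereocentre is created: the C2–O bond is never broken, so the (S) configuration set by the CBS catalyst in step 10 is carried over with retention, and C4 stays an epimer mixture. The selectivity needed is reductive elimination over beta-hydride elimination of the benzylic alkoxide, which would give the ketone and the debrominated arene and could erode C2 through reversible hydride transfer; the bulky, electron-rich di-tert-butyl biaryl phosphine speeds C–O reductive elimination, and the bromide has only the tether as ortho substituent, so oxidative addition is unhindered. The C4 silyl ether shuts off base-induced retro-aldol cleavage and dehydration, and neither alkene can reach the arylpalladium centre intramolecularly.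

Step 12
Reactants: 18 (2S)-flavan-4-ol silyl ether (both C4 epimers)
Product: 19 (2S)-6-[(1E,3S)-3,7-dimethylocta-1,6-dien-1-yl]-5,7-bis(methoxymethoxy)-2-[4-(methoxymethoxy)phenyl]chroman-4-ol (both C4 epimers)
Conditions: Bu4NF, THF, 0 °C → rt
Reagents that add atoms: none
Why: Fluoride-induced silyl ether cleavage driven by Si–F bond formation; MOM ethers, alkenes and the C2 ether are inert to it.

Step 13
Reactants: 19 (2S)-flavan-4-ol (both C4 epimers)
Product: 20 (2S)-6-[(1E,3S)-3,7-dimethylocta-1,6-dien-1-yl]-5,7-bis(methoxymethoxy)-2-[4-(methoxymethoxy)phenyl]chroman-4-one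
Conditions: Dess–Martin periodinane, NaHCO3, CH2Cl2, 0 °C → rt
Reagents that add atoms: none
Why: Dess–Martin oxidation of the benzylic secondary alcohol to the aryl ketone under buffered conditions; both C4 epimers converge to one compound and C2 is not touched.

Step 14
Reactants: 20 (2S)-tris-MOM flavanone
Product: 21 (2S)-6-[(1E,3S)-3,7-dimethylocta-1,6-dien-1-yl]-5,7-dihydroxy-2-(4-hydroxyphenyl)chroman-4-one (CNP0150993.1)
Conditions: 3 M aq. HCl, MeOH/THF, 40 °C, stopped as soon as the last MOM group is gone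
Reagents that add atoms: none
Why: Acid-catalysed acetal solvolysis (MOM cleavage), the 5-O-MOM next to the carbonyl going first; mild acid and short exposure should spare the two alkenes and avoid ring opening to the chalcone, so C2 stays (S).

**Compound list**
1 | (S)-citronellal | CC(C)=CCC[C@H](C)CC=O | starting material
2 | (3S)-3,7-dimethylocta-1,6-dien-1-yl nonafluorobutanesulfonate (E/Z mixture) | CC(C)=CCC[C@H](C)C=COS(=O)(=O)C(F)(F)C(F)(F)C(F)(F)C(F)(F)F | intermediate (not isolated)
3 | (S)-3,7-dimethyloct-6-en-1-yne | CC(C)=CCC[C@H](C)C#C | intermediate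
4 | 2-[(1E,3S)-3,7-dimethylocta-1,6-dien-1-yl]-4,4,5,5-tetramethyl-1,3,2-dioxaborolane | CC(C)=CCC[C@H](C)/C=C/B1OC(C)(C)C(C)(C)O1 | intermediate
5 | 5-bromoresorcinol | Oc1cc(O)cc(Br)c1 | starting material
6 | (2-bromo-4,6-dihydroxyphenyl)methylidene-dimethyliminium chloride | C[N+](C)=Cc1c(O)cc(O)cc1Br.[Cl-] | intermediate (not isolated)
7 | 2-bromo-4,6-dihydroxybenzaldehyde | O=Cc1c(O)cc(O)cc1Br | intermediate
8 | 6-bromo-2,4-dihydroxy-3-iodobenzaldehyde | O=Cc1c(Br)cc(O)c(I)c1O | intermediate
9 | 6-bromo-3-iodo-2,4-bis(methoxymethoxy)benzaldehyde | O=Cc1c(Br)cc(OCOC)c(I)c1OCOC | intermediate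
10 | 6-bromo-3-[(1E,3S)-3,7-dimethylocta-1,6-dien-1-yl]-2,4-bis(methoxymethoxy)benzaldehyde | CC(C)=CCC[C@H](C)/C=C/c1c(OCOC)cc(Br)c(C=O)c1OCOC | intermediate
11 | 1-(4-hydroxyphenyl)ethanone | CC(=O)c1ccc(O)cc1 | starting material
12 | 1-[4-(methoxymethoxy)phenyl]ethanone | CC(=O)c1ccc(OCOC)cc1 | intermediate
13 | lithium 1-[4-(methoxymethoxy)phenyl]ethenolate | [Li]OC(=C)c1ccc(OCOC)cc1 | intermediate (not isolated)
14 | lithium alkoxide of the aldol adduct 15 (both C3 epimers) | CC(C)=CCC[C@H](C)/C=C/c1c(OCOC)cc(Br)c(C(O[Li])CC(=O)c2ccc(OCOC)cc2)c1OCOC | intermediate (not isolated)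
15 | 3-{6-bromo-3-[(1E,3S)-3,7-dimethylocta-1,6-dien-1-yl]-2,4-bis(methoxymethoxy)phenyl}-3-hydroxy-1-[4-(methoxymethoxy)phenyl]propan-1-one (both C3 epimers) | CC(C)=CCC[C@H](C)/C=C/c1c(OCOC)cc(Br)c(C(O)CC(=O)c2ccc(OCOC)cc2)c1OCOC | intermediate
16 | 3-{6-bromo-3-[(1E,3S)-3,7-dimethylocta-1,6-dien-1-yl]-2,4-bis(methoxymethoxy)phenyl}-3-[(tert-butyldimethylsilyl)oxy]-1-[4-(methoxymethoxy)phenyl]propan-1-one (both C3 epimers) | CC(C)=CCC[C@H](C)/C=C/c1c(OCOC)cc(Br)c(C(O[Si](C)(C)C(C)(C)C)CC(=O)c2ccc(OCOC)cc2)c1OCOC | intermediate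
17 | (1S)-3-{6-bromo-3-[(1E,3S)-3,7-dimethylocta-1,6-dien-1-yl]-2,4-bis(methoxymethoxy)phenyl}-3-[(tert-butyldimethylsilyl)oxy]-1-[4-(methoxymethoxy)phenyl]propan-1-ol (both C3 epimers) | CC(C)=CCC[C@H](C)/C=C/c1c(OCOC)cc(Br)c(C(O[Si](C)(C)C(C)(C)C)C[C@H](O)c2ccc(OCOC)cc2)c1OCOC | intermediate (key-step precursor)
18 | (2S)-4-[(tert-butyldimethylsilyl)oxy]-6-[(1E,3S)-3,7-dimethylocta-1,6-dien-1-yl]-5,7-bis(methoxymethoxy)-2-[4-(methoxymethoxy)phenyl]chromane (both C4 epimers) | CC(C)=CCC[C@H](C)/C=C/c1c(OCOC)cc2c(c1OCOC)C(O[Si](C)(C)C(C)(C)C)C[C@@H](c1ccc(OCOC)cc1)O2 | intermediate (key-step product)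
19 | (2S)-6-[(1E,3S)-3,7-dimethylocta-1,6-dien-1-yl]-5,7-bis(methoxymethoxy)-2-[4-(methoxymethoxy)phenyl]chroman-4-ol (both C4 epimers) | CC(C)=CCC[C@H](C)/C=C/c1c(OCOC)cc2c(c1OCOC)C(O)C[C@@H](c1ccc(OCOC)cc1)O2 | intermediate
20 | (2S)-6-[(1E,3S)-3,7-dimethylocta-1,6-dien-1-yl]-5,7-bis(methoxymethoxy)-2-[4-(methoxymethoxy)phenyl]chroman-4-one | CC(C)=CCC[C@H](C)/C=C/c1c(OCOC)cc2c(c1OCOC)C(=O)C[C@@H](c1ccc(OCOC)cc1)O2 | intermediate
21 | (2S)-6-[(1E,3S)-3,7-dimethylocta-1,6-dien-1-yl]-5,7-dihydroxy-2-(4-hydroxyphenyl)chroman-4-one | CC(C)=CCC[C@H](C)/C=C/c1c(O)cc2c(c1O)C(=O)C[C@@H](c1ccc(O)cc1)O2 | target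

**Step count**
Total: 14 steps. Longest linear sequence: 11 steps (5-bromoresorcinol through steps 3, 4, 5, 6, 8, 9, 10, 11, 12, 13, 14).

**Steps most likely to fail**

1. Step 11 (ring C closure). Beta-hydride elimination from the palladium alkoxide may outrun C–O reductive elimination, which would lead to hydrodebromination, oxidation of the carbinol and possibly erosion at C2. The fallback forms the other C–O bond of O1 instead. It sets out from 16:
   - Miyaura borylation (B2pin2, PdCl2(dppf), KOAc, dioxane, 85 °C) would give 3-[(tert-butyldimethylsilyl)oxy]-3-{3-[(1E,3S)-3,7-dimethylocta-1,6-dien-1-yl]-2,4-bis(methoxymethoxy)-6-(4,4,5,5-tetramethyl-1,3,2-dioxaborolan-2-yl)phenyl}-1-[4-(methoxymethoxy)phenyl]propan-1-one F1.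
   - Oxidation with NaBO3·4H2O in THF/H2O would give the C8a phenol 3-[(tert-butyldimethylsilyl)oxy]-3-{3-[(1E,3S)-3,7-dimethylocta-1,6-dien-1-yl]-6-hydroxy-2,4-bis(methoxymethoxy)phenyl}-1-[4-(methoxymethoxy)phenyl]propan-1-one F2.
   - Reduction with (S)-2-methyl-CBS-oxazaborolidine and catecholborane would give the (1R)-carbinol (1R)-3-[(tert-butyldimethylsilyl)oxy]-3-{3-[(1E,3S)-3,7-dimethylocta-1,6-dien-1-yl]-6-hydroxy-2,4-bis(methoxymethoxy)phenyl}-1-[4-(methoxymethoxy)phenyl]propan-1-ol F3.
   - Mitsunobu cyclisation (PPh3, DIAD, THF, 0 °C) would close ring C by displacement at C2 with inversion and come back to the route at 18.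

2. Step 4 (iodination). The chelated hydroxyl may steer iodine to the carbon next to bromine, or a second iodination may follow. The fallback iodinates before the formyl group exists. It sets out from 5:
   - I2/NaHCO3 in water would give the symmetrical 5-bromo-2-iodobenzene-1,3-diol F4, as in the known 2-iodination of resorcinol.
   - MOMCl/i-Pr2NEt would give 5-bromo-2-iodo-1,3-bis(methoxymethoxy)benzene F5.
   - Suzuki coupling with 4 (Pd(PPh3)4, K3PO4) at the iodide would give 5-bromo-2-[(1E,3S)-3,7-dimethylocta-1,6-dien-1-yl]-1,3-bis(methoxymethoxy)benzene F6; here the bromide is not activated by an ortho formyl group.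
   - Directed ortho-lithiation with lithium 2,2,6,6-tetramethylpiperidide (THF, −78 °C) at the only ring C–H type, between bromine and a MOM ether, followed by DMF, would come back to the route at 10.

3. Step 14 (global MOM cleavage). Protic acid may add methanol across the electron-rich styrene or the trisubstituted alkene, or induce cyclisation onto a freed phenol, and partial ring opening to the chalcone may erode C2. The fallback avoids protic acid and sets out from 20:
   - TMSOTf with 2,2'-bipyridyl (CH2Cl2, 0 °C → rt) would exchange the three aryl MOM ethers for silyl ethers, giving (2S)-6-[(1E,3S)-3,7-dimethylocta-1,6-dien-1-yl]-5,7-bis(trimethylsilyloxy)-2-[4-(trimethylsilyloxy)phenyl]chroman-4-one F7.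
   - Addition of water would hydrolyse the silyl ethers at near-neutral pH and come back to the route at 21.

**Further compounds**
F1 | step 11 | 3-[(tert-butyldimethylsilyl)oxy]-3-{3-[(1E,3S)-3,7-dimethylocta-1,6-dien-1-yl]-2,4-bis(methoxymethoxy)-6-(4,4,5,5-tetramethyl-1,3,2-dioxaborolan-2-yl)phenyl}-1-[4-(methoxymethoxy)phenyl]propan-1-one | CC(C)=CCC[C@H](C)/C=C/c1c(OCOC)cc(B2OC(C)(C)C(C)(C)O2)c(C(O[Si](C)(C)C(C)(C)C)CC(=O)c2ccc(OCOC)cc2)c1OCOC
F2 | step 11 | 3-[(tert-butyldimethylsilyl)oxy]-3-{3-[(1E,3S)-3,7-dimethylocta-1,6-dien-1-yl]-6-hydroxy-2,4-bis(methoxymethoxy)phenyl}-1-[4-(methoxymethoxy)phenyl]propan-1-one | CC(C)=CCC[C@H](C)/C=C/c1c(OCOC)cc(O)c(C(O[Si](C)(C)C(C)(C)C)CC(=O)c2ccc(OCOC)cc2)c1OCOC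
F3 | step 11 | (1R)-3-[(tert-butyldimethylsilyl)oxy]-3-{3-[(1E,3S)-3,7-dimethylocta-1,6-dien-1-yl]-6-hydroxy-2,4-bis(methoxymethoxy)phenyl}-1-[4-(methoxymethoxy)phenyl]propan-1-ol | CC(C)=CCC[C@H](C)/C=C/c1c(OCOC)cc(O)c(C(O[Si](C)(C)C(C)(C)C)C[C@@H](O)c2ccc(OCOC)cc2)c1OCOC
F4 | step 4 | 5-bromo-2-iodobenzene-1,3-diol | Oc1cc(Br)cc(O)c1I
F5 | step 4 | 5-bromo-2-iodo-1,3-bis(methoxymethoxy)benzene | COCOc1cc(Br)cc(OCOC)c1I
F6 | step 4 | 5-bromo-2-[(1E,3S)-3,7-dimethylocta-1,6-dien-1-yl]-1,3-bis(methoxymethoxy)benzene | CC(C)=CCC[C@H](C)/C=C/c1c(OCOC)cc(Br)cc1OCOC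
F7 | step 14 | (2S)-6-[(1E,3S)-3,7-dimethylocta-1,6-dien-1-yl]-5,7-bis(trimethylsilyloxy)-2-[4-(trimethylsilyloxy)phenyl]chroman-4-one | CC(C)=CCC[C@H](C)/C=C/c1c(O[Si](C)(C)C)cc2c(c1O[Si](C)(C)C)C(=O)C[C@@H](c1ccc(O[Si](C)(C)C)cc1)O2
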